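**Plan**
Numbering: dibenzofuran ring A = C1–C4, C4a, C9b (bridge on C1, OH on C3); ring B = C5a–C9a (bridge on C7); ring C = the 1,2-dioxygenated ring; ring D = the para-phenylene. Benzofuran C2, C3 and C6 of the intermediates become C4a, C9b and C7.
Enabling feature: in ring A the hydroxyl carbon C3 is linked to the oxygen-bearing furan carbon C4a through a single CH (C4), and the bridge carbon C1 sits on C9b. C3–C4 can therefore be read as a ketene on benzofuran C2, and C1=C2 as a 1,1-disubstituted alkene on benzofuran C3.
Cuts, in retrosynthetic order: ring C O–CH3; ring A at C2–C3 (electrocyclisation) and C4–C4a (Wolff shift), back to a macrocyclic diazoketone; the benzofuran C3–alkenyl bond of the 18-membered ring; furan C2–C3; the chain carbons of the ring D bridge; the C7–CH2 bond of the ring B/ring C bridge; the ring D C–O bond.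
Forward order: ring C–O–ring D ether (SNAr), ring B/ring C bibenzyl bridge (Heck, hydrogenation), butynyl chain on ring D, furan ring (Dieckmann), macrocycle (Suzuki–Miyaura), ring A (photo-Wolff plus six-electron closure), final O-demethylation.
Stereochemistry: the target has no stereocentre. The stilbene geometry and one racemic carbinol met on the way are both erased.

Key step: step 14

Remark on the chemistry: the SMILES of asterelin A carries no stereodescriptor, so any conformational chirality of the macrocycle is taken as not fixed and is not addressed.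

**Step 1**
Reactants: 1 isovanillin
Product: 2 2-methoxy-5-vinylphenol
Conditions: MePPh3Br (2.3 equiv), KOtBu (2.3 equiv), THF, 0 °C → rt
Reagents that add atoms: methyltriphenylphosphonium bromide, C[P+](c1ccccc1)(c1ccccc1)c1ccccc1.[Br-]
Why: Wittig methylenation of a non-enolisable aryl aldehyde; the extra equivalent of base only stores the phenol as its inert phenoxide until work-up.

**Step 2**
Reactants: 2 2-methoxy-5-vinylphenol; 3 4-fluorobenzaldehyde
Product: 4 4-(2-methoxy-5-vinylphenoxy)benzaldehyde
Conditions: Cs2CO3 (1.5 equiv), BHT (cat.), DMF, 80 °C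
Reagents that add atoms: none
Why: Nucleophilic aromatic substitution by addition–elimination, in which the para-formyl group stabilises the Meisenheimer adduct so that the phenoxide displaces fluoride; because ring C already carries vinyl in place of its aldehyde, the two ends of the arm are differentiated.

**Step 3**
Reactants: 5 methyl 4-bromo-2-hydroxybenzoate; 6 methyl bromoacetate
Product: 7 methyl 4-bromo-2-(2-methoxy-2-oxoethoxy)benzoate
Conditions: K2CO3 (1.5 equiv), acetone, reflux
Reagents that add atoms: none
Why: Williamson O-alkylation of the salicylate phenol by an activated primary bromide; carbonate in acetone is too weak to start the Dieckmann closure.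

**Step 4**
Reactants: 4 4-(2-methoxy-5-vinylphenoxy)benzaldehyde; 7 methyl 4-bromo-2-(2-methoxy-2-oxoethoxy)benzoate
Product: 8 methyl 4-[(E)-2-{3-(4-formylphenoxy)-4-methoxyphenyl}ethenyl]-2-(2-methoxy-2-oxoethoxy)benzoate
Conditions: Pd(OAc)2 (3 mol %), P(o-tol)3 (6 mol %), Et3N (2 equiv), DMF, 100 °C
Reagents that add atoms: none
Why: Mizoroki–Heck reaction, in which the bromide para to the ester adds readily to zerovalent palladium and the styrene is arylated at its terminal carbon; syn insertion and syn β-hydride elimination give the E-stilbene, whose geometry is erased in step 5.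

**Step 5**
Reactants: 8 E-stilbene aldehyde
Product: 9 methyl 4-{2-[3-(4-formylphenoxy)-4-methoxyphenyl]ethyl}-2-(2-methoxy-2-oxoethoxy)benzoate
Conditions: H2 (1 atm), 10 % Pd/C, Ph2S (1 mol %), EtOAc, rt
Reagents that add atoms: none
Why: Catalytic hydrogenation over sulfide-poisoned Pd/C, a catalyst type known to saturate alkenes while leaving aromatic aldehydes, esters and aryl ethers untouched.

**Step 6**
Reactants: 9 bibenzyl aldehyde
Product: 10 methyl 4-(2-{3-[4-(1-hydroxybut-3-yn-1-yl)phenoxy]-4-methoxyphenyl}ethyl)-2-(2-methoxy-2-oxoethoxy)benzoate (racemic)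
Conditions: propargyl bromide (1.5 equiv), Zn dust (2 equiv), THF–sat. aq NH4Cl, 0 °C → rt
Reagents that add atoms: propargyl bromide, BrCC#C
Why: Zinc Barbier propargylation, in which the allenylzinc bromide formed in the flask attacks the aldehyde by an SE2' path and ignores the esters; the carbinol centre forms without control (racemic) and is removed in step 7.

**Step 7**
Reactants: 10 homopropargylic benzylic alcohol
Product: 11 methyl 4-(2-{3-[4-(but-3-yn-1-yl)phenoxy]-4-methoxyphenyl}ethyl)-2-(2-methoxy-2-oxoethoxy)benzoate
Conditions: Et3SiH (3 equiv), CF3CO2H (10 equiv), CH2Cl2, 0 °C → rt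
Reagents that add atoms: none
Why: Ionic hydrogenation, in which acid ionises the benzylic alcohol to a cation stabilised by the para-aryloxy group and excess silane quenches it by hydride transfer; the alkyne, esters and ethers stay inert.

**Step 8**
Reactants: 11 butynyl diester
Product: 12 methyl 6-(2-{3-[4-(but-3-yn-1-yl)phenoxy]-4-methoxyphenyl}ethyl)-3-hydroxy-1-benzofuran-2-carboxylate
Conditions: NaOMe (2 equiv), MeOH–THF, 50 °C; then 1 M HCl, 0 °C
Reagents that add atoms: none
Why: Dieckmann condensation, in which the aryloxyacetate enolate attacks the ortho benzoate ester (5-exo-trig) and formation of the 3-hydroxybenzofuran enolate drives the equilibrium; methoxide matches the esters and is too weak to isomerise the alkyne.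

**Step 9**
Reactants: 12 3-hydroxybenzofuran ester
Product: 13 methyl 6-(2-{3-[4-(but-3-yn-1-yl)phenoxy]-4-methoxyphenyl}ethyl)-3-(trifluoromethylsulfonyloxy)-1-benzofuran-2-carboxylate
Conditions: Tf2O (1.2 equiv), pyridine (2.5 equiv), CH2Cl2, −20 → 0 °C
Reagents that add atoms: triflic anhydride, O=S(=O)(OS(=O)(=O)C(F)(F)F)C(F)(F)F
Why: O-sulfonylation of the acidic enol, giving a 3-triflyloxybenzofuran-2-carboxylate of the kind established as a cross-coupling electrophile; no other hydroxyl group competes.

**Step 10**
Reactants: 13 alkynyl triflate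
Product: 14 methyl 6-[2-(4-methoxy-3-{4-[3-(4,4,5,5-tetramethyl-1,3,2-dioxaborolan-2-yl)but-3-en-1-yl]phenoxy}phenyl)ethyl]-3-(trifluoromethylsulfonyloxy)-1-benzofuran-2-carboxylate
Conditions: B2pin2 (1.1 equiv), (CAAC)CuCl (5 mol %; CAAC = 1-(2,6-diisopropylphenyl)-3,3-diethyl-5,5-dimethylpyrrolidin-2-ylidene), NaOtBu (10 mol %), MeOH (2 equiv), THF, rt
Reagents that add atoms: bis(pinacolato)diboron, CC1(C)OB(OC1(C)C)B1OC(C)(C)C(C)(C)O1
Why: Copper-catalysed Markovnikov protoboration of a terminal alkyne, in which the strongly donating carbene ligand should steer syn addition of Cu–Bpin with boron on the internal carbon and methanol protonates the alkenylcopper; monovalent copper does not insert into the aryl triflate.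

**Step 11**
Reactants: 14 alkenylboronate triflate
Product: 15 macrocyclic methyl 3-(alk-1-en-2-yl)benzofuran-2-carboxylate (18-membered ring; benzofuran C3–C(=CH2)–CH2CH2–ring D–O–ring C–CH2CH2–benzofuran C6)
Conditions: Pd(OAc)2 (10 mol %), SPhos (20 mol %), K3PO4 (3 equiv), 1,4-dioxane–H2O (20:1), 80 °C, 14 added by syringe pump over 12 h (final 1 mM)
Reagents that add atoms: none
Why: Intramolecular Suzuki–Miyaura coupling, in which the C3 triflate activated by the C2 ester adds quickly to zerovalent palladium and slow addition keeps ring closure ahead of oligomerisation; the ring closes while the future C1 is still a freely rotating alkenyl carbon, so little strain is met.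

**Step 12**
Reactants: 15 macrocyclic methyl ester
Product: 16 macrocyclic 3-(alk-1-en-2-yl)benzofuran-2-carboxylic acid
Conditions: LiOH·H2O (5 equiv), THF–MeOH–H2O, rt; then cold 0.5 M HCl to pH 3–4
Reagents that add atoms: lithium hydroxide, [Li+].[OH-]
Why: Ester saponification by acyl–oxygen cleavage; brief, cold and only mildly acidic work-up avoids acid-catalysed lactonisation of the acid onto the neighbouring alkene.

**Step 13**
Reactants: 16 macrocyclic acid
Product: 18 macrocyclic 2-diazoacetyl-3-(alk-1-en-2-yl)benzofuran, via acid chloride 17 (not isolated)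
Conditions: Me2C=C(Cl)NMe2 (1.2 equiv), CH2Cl2, 0 °C; then CH2N2 (excess), Et2O, 0 °C, dark
Reagents that add atoms: diazomethane, C=[N+]=[N-]; 1-chloro-N,N,2-trimethylprop-1-en-1-amine, CC(C)=C(Cl)N(C)C (supplies the chlorine of 17)
Why: Arndt–Eistert acylation of diazomethane, in which the α-chloroenamine makes the acid chloride under neutral conditions with no free HCl to attack the alkene; C-acylation of CH2N2 and deprotonation by a second equivalent give the diazoketone.

**Step 14**
Reactants: 18 macrocyclic diazoketone
Product: 21 asterelin A ring C monomethyl ether, via dienylketene 19 (not isolated), via cyclohexadienone 20 (not isolated)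
Conditions: hν (medium-pressure Hg lamp, Pyrex, λ > 300 nm), dry degassed ClCH2CH2Cl (2 mM), 20 °C; then 80 °C, dark
Reagents that add atoms: none
Why: Direct excitation of the s-Z diazoketone ejects N2 while benzofuran C2 shifts from the carbonyl carbon to the diazo carbon (this makes C4–C4a), leaving ketene 19 in which the ketene C=C, the furan C2=C3 bond and the exocyclic methylene are conjugated. This triene then closes thermally in the disrotatory six-electron mode, bonding the ketene carbonyl carbon to the =CH2 carbon (C3–C2) so that ring A forms as a six-membered carbocycle in dienone 20, and enolisation gives phenol 21. The closest known chemistry is the photo-Wolff rearrangement of ortho-alkenyl aryl diazoketones to phenols, which is the last phase of the Danheiser benzannulation. No stereocentre is created. The Wolff/pericyclic channel must beat carbene cyclopropanation of the adjacent alkene, dipolar addition of the diazo group, and capture of the ketene by nucleophiles including the product phenol; metal-free irradiation, a dry non-nucleophilic solvent and high dilution serve this. In the substrate, the marked double-bond character of the furan C2=C3 bond lowers the cost of closure, the tether to benzofuran C6 draws the homobenzylic chain to the C4–H side so that the methylene faces the ketene, and the energy released by N2 extrusion and aromatisation of ring A offsets the strain of rigidifying the macrocycle.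

**Step 15**
Reactants: 21 asterelin A ring C monomethyl ether
Product: 22 asterelin A
Conditions: BBr3 (4 equiv), CH2Cl2, −78 → 0 °C; then H2O
Reagents that add atoms: none
Why: Lewis-acid aryl methyl ether cleavage, in which boron binds the methoxy oxygen and bromide attacks the methyl carbon (SN2); the diaryl ether and dibenzofuran C–O bonds offer no sp3 carbon and survive.

**Compound list**
1 | isovanillin | COc1ccc(C=O)cc1O | starting material
2 | 2-methoxy-5-vinylphenol | COc1ccc(C=C)cc1O | intermediate
3 | 4-fluorobenzaldehyde | O=Cc1ccc(F)cc1 | starting material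
4 | 4-(2-methoxy-5-vinylphenoxy)benzaldehyde | COc1ccc(C=C)cc1Oc1ccc(C=O)cc1 | intermediate
5 | methyl 4-bromo-2-hydroxybenzoate | COC(=O)c1ccc(Br)cc1O | starting material
6 | methyl bromoacetate | COC(=O)CBr | starting material
7 | methyl 4-bromo-2-(2-methoxy-2-oxoethoxy)benzoate | COC(=O)COc1cc(Br)ccc1C(=O)OC | intermediate
8 | E-stilbene aldehyde diester | COC(=O)COc1cc(/C=C/c2ccc(OC)c(Oc3ccc(C=O)cc3)c2)ccc1C(=O)OC | intermediate
9 | bibenzyl aldehyde diester | COC(=O)COc1cc(CCc2ccc(OC)c(Oc3ccc(C=O)cc3)c2)ccc1C(=O)OC | intermediate
10 | homopropargylic alcohol diester (racemic) | COC(=O)COc1cc(CCc2ccc(OC)c(Oc3ccc(C(O)CC#C)cc3)c2)ccc1C(=O)OC | intermediate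
11 | butynyl diester | COC(=O)COc1cc(CCc2ccc(OC)c(Oc3ccc(CCC#C)cc3)c2)ccc1C(=O)OC | intermediate
12 | 3-hydroxybenzofuran-2-carboxylate with butynyl arm | COC(=O)c1oc2cc(CCc3ccc(OC)c(Oc4ccc(CCC#C)cc4)c3)ccc2c1O | intermediate
13 | 3-triflyloxybenzofuran-2-carboxylate with butynyl arm | COC(=O)c1oc2cc(CCc3ccc(OC)c(Oc4ccc(CCC#C)cc4)c3)ccc2c1OS(=O)(=O)C(F)(F)F | intermediate
14 | alkenyl pinacolboronate triflate | COC(=O)c1oc2cc(CCc3ccc(OC)c(Oc4ccc(CCC(=C)B5OC(C)(C)C(C)(C)O5)cc4)c3)ccc2c1OS(=O)(=O)C(F)(F)F | intermediate
15 | macrocyclic methyl 3-(alk-1-en-2-yl)benzofuran-2-carboxylate | COC(=O)c1oc2cc3ccc2c1C(=C)CCc1ccc(cc1)Oc1cc(ccc1OC)CC3 | intermediate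
16 | macrocyclic benzofuran-2-carboxylic acid | OC(=O)c1oc2cc3ccc2c1C(=C)CCc1ccc(cc1)Oc1cc(ccc1OC)CC3 | intermediate
17 | macrocyclic benzofuran-2-carbonyl chloride (not isolated) | ClC(=O)c1oc2cc3ccc2c1C(=C)CCc1ccc(cc1)Oc1cc(ccc1OC)CC3 | intermediate
18 | macrocyclic 2-diazoacetyl-3-(alk-1-en-2-yl)benzofuran | [N-]=[N+]=CC(=O)c1oc2cc3ccc2c1C(=C)CCc1ccc(cc1)Oc1cc(ccc1OC)CC3 | intermediate
19 | macrocyclic benzofuran-2-ylketene (dienylketene, not isolated) | O=C=Cc1oc2cc3ccc2c1C(=C)CCc1ccc(cc1)Oc1cc(ccc1OC)CC3 | intermediate
20 | macrocyclic dibenzofuran-3(2H)-one (cyclohexadienone, not isolated) | O=C1CC2=C3C(=C1)Oc1cc(ccc13)CCc1ccc(OC)c(c1)Oc1ccc(cc1)CC2 | intermediate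
21 | asterelin A ring C monomethyl ether | Oc1cc2c3c(c1)oc1cc(ccc13)CCc1ccc(OC)c(c1)Oc1ccc(cc1)CC2 | intermediate
22 | asterelin A | Oc1cc2c3c(c1)oc1cc(ccc13)CCc1ccc(O)c(c1)Oc1ccc(cc1)CC2 | target

**Total steps:** 15. **Longest linear sequence:** 14 (steps 1, 2 and 4–15, from isovanillin).

**Steps most likely to fail**

Step 14. Several processes may go wrong:
- the freshly formed phenol may be acylated by ketene still present;
- the neighbouring methylene may undergo carbene-type cyclopropanation;
- the diazo group may add slowly to that alkene in the dark before irradiation;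
- secondary photolysis may occur.

Fallback, from 18 back to 21: the ketene is first trapped on purpose and then regenerated thermally under acylating conditions. PhCO2Ag (10 mol %) and Et3N in THF–H2O take 18 through a silver-promoted Wolff rearrangement, via 19, to the macrocyclic benzofuran-2-ylacetic acid F1. Heating in Ac2O with NaOAc (120 °C) converts it into the mixed acetic anhydride F2, which loses acetic acid to give 19 again. Closure through 20 follows, and the phenol is acetylated at once to the ring A C3 acetate F3, so it cannot consume ketene. This is the known dehydrative benzannulation of 3,5-dienoic acids. K2CO3 in MeOH removes the acetate and returns 21.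

Step 11. Three processes may go wrong:
- oligomerisation may outrun closure of the 18-membered ring;
- the α-substituted alkenylboronate may protodeboronate;
- base may cleave the S–O bond of the activated triflate back to the enol.

Fallback, from 13 back to 15, bypassing steps 10 and 11: Markovnikov addition of HI, generated from Me3SiCl, NaI and H2O in MeCN at rt, gives the 2-iodoalkene triflate F4. This bis-electrophile is then treated at 2 mM with PdCl2(dppf), B2pin2 and KOAc in DMSO at 80 °C. The alkenyl iodide is the faster partner in oxidative addition and is borylated slowly to 14. Compound 14 does not accumulate, because it couples with the triflate in the same flask (domino Miyaura borylation and intramolecular Suzuki–Miyaura macrocyclisation). Anhydrous acetate replaces aqueous phosphate, so the hydrolytic side paths lose their reagent, and the low stationary concentration of boronate acts as added dilution.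

Step 10. Two processes may go wrong: boron may leak to the terminal carbon of an electronically unbiased alkyl alkyne, and the alkoxide co-catalyst may cause methanolysis of the triflate.

Fallback, from 11 back to 14: the regiochemistry is fixed by polar HI addition, and palladium brings in boron before any triflate exists.
- Me3SiCl, NaI and H2O in MeCN turn 11 into the 2-iodoalkene diester F5.
- PdCl2(PPh3)2, PPh3, KOPh and B2pin2 in toluene at 50 °C (Miyaura borylation of an alkenyl halide) give the alkenylboronate diester F6.
- NaOMe in MeOH–THF closes the furan by Dieckmann condensation to the 3-hydroxybenzofuran alkenylboronate F7; alkenyl pinacol boronates are slow to protodeboronate under base.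
- Tf2O and pyridine in CH2Cl2 then give 14.

**Further compounds**
F1 | step 14 | macrocyclic 2-[3-(alk-1-en-2-yl)benzofuran-2-yl]acetic acid | OC(=O)Cc1oc2cc3ccc2c1C(=C)CCc1ccc(cc1)Oc1cc(ccc1OC)CC3
F2 | step 14 | mixed acetic anhydride of F1 (not isolated) | CC(=O)OC(=O)Cc1oc2cc3ccc2c1C(=C)CCc1ccc(cc1)Oc1cc(ccc1OC)CC3
F3 | step 14 | asterelin A ring C methyl ether, ring A C3 acetate | CC(=O)Oc1cc2c3c(c1)oc1cc(ccc13)CCc1ccc(OC)c(c1)Oc1ccc(cc1)CC2
F4 | step 11 | 2-iodoalkene triflate | COC(=O)c1oc2cc(CCc3ccc(OC)c(Oc4ccc(CCC(I)=C)cc4)c3)ccc2c1OS(=O)(=O)C(F)(F)F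
F5 | step 10 | 2-iodoalkene diester | COC(=O)COc1cc(CCc2ccc(OC)c(Oc3ccc(CCC(I)=C)cc3)c2)ccc1C(=O)OC
F6 | step 10 | alkenylboronate diester | COC(=O)COc1cc(CCc2ccc(OC)c(Oc3ccc(CCC(=C)B4OC(C)(C)C(C)(C)O4)cc3)c2)ccc1C(=O)OC
F7 | step 10 | 3-hydroxybenzofuran alkenylboronate | COC(=O)c1oc2cc(CCc3ccc(OC)c(Oc4ccc(CCC(=C)B5OC(C)(C)C(C)(C)O5)cc4)c3)ccc2c1O
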